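## Retrosynthetic overview
1. There is one disconnection, at the O–CH2 (alkyl C–O) bond of the ester. It gives 1-hexacosanol 1 as the latent C1 electrophile and 3-(4-hydroxyphenyl)propanoic acid 2 as the O-nucleophile.
2. In the forward direction, a dehydrative, redox-neutral P(V)-catalysed substitution joins 1 and 2 directly to the target 3, with water as the only by-product.
3. No protecting group is needed. No acyl electrophile is ever generated and the phenol stays protonated, so one step is defensible.
4. No ring is formed, since the para-disubstituted benzene ring arrives intact with 2. There is no stereocentre to set.

Assumption: the target has no stereocentre and no stereogenic double bond, so it is achiral and the given SMILES describes it completely.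
Assumption: the phosphorus species of the catalytic cycle in step 1 are states of the catalyst, not compounds of the route, so they are described in words and carry no number.
Catalyst of step 1: (2-hydroxybenzyl)diphenylphosphine oxide, O=P(Cc1ccccc1O)(c1ccccc1)c1ccccc1. It is commercially available, used at 10 mol %, and leaves the step unchanged.

## Route

Step 1
Reactants: 1 1-hexacosanol; 2 3-(4-hydroxyphenyl)propanoic acid
Product: 3 hexacosyl 3-(4-hydroxyphenyl)propanoate
Conditions: 1 (1.0 equiv), 2 (1.3 equiv), (2-hydroxybenzyl)diphenylphosphine oxide (10 mol %), xylenes (0.25 M), reflux (ca. 140 °C), Dean–Stark, N2, 48 h; then aq NaHCO3 wash, recrystallisation from acetone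
Reagents that add atoms: none
Why: Proposed new method: a redox-neutral phosphine-oxide-catalysed Mitsunobu-type substitution, so far shown for electron-poor, markedly acidic pronucleophiles such as nitrobenzoic acids, is extended to an unactivated aliphatic acid (pKa about 4.6) that also carries a free phenol: the catalyst's phenol closes onto its P=O with loss of water (removed azeotropically) to give a strained five-membered oxyphosphonium, 1 opens this ring to a hexacosyloxyphosphonium ion whose counter-ion is the carboxylate of 2, and SN2 attack of that carboxylate at the unhindered C1 of the chain forms the O–CH2 bond and returns the phosphine oxide; the estimated penalty of about 3 kcal/mol that the weaker acid pays in ion-pair formation (net of its more nucleophilic carboxylate) should be repaid by the lower SN2 barrier of an unbranched primary carbon compared with the secondary alcohols that already turn over, the phenol (pKa about 10) is never ionised and no acyl electrophile exists, so neither aryl ether nor phenyl ester oligomers should form, no stereocentre is created, and the closest known reaction types are the stoichiometric Mitsunobu esterification and its catalytic dehydrative variant with nitrobenzoic acids.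

## Compound list
1 | 1-hexacosanol (ceryl alcohol) | CCCCCCCCCCCCCCCCCCCCCCCCCCO | starting material
2 | 3-(4-hydroxyphenyl)propanoic acid (phloretic acid) | O=C(O)CCc1ccc(O)cc1 | starting material
3 | hexacosyl 3-(4-hydroxyphenyl)propanoate (CNP0312891.0) | CCCCCCCCCCCCCCCCCCCCCCCCCCOC(=O)CCc1ccc(O)cc1 | target

## Totals
Total step count: 1
Longest linear sequence: 1

## Steps most likely to fail
The route has only one step, so the ranking has one entry.

1. Step 1 (the proposed new step).

Risk: acid 2 is about three pKa units weaker than the pronucleophiles for which this catalysis is established. The alkoxyphosphonium carboxylate may therefore be populated too little for turnover. Signs of failure would be any of the following: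
- unchanged 1;
- dihexacosyl ether, from attack of a second molecule of 1 on the activated alcohol;
- catalyst parked reversibly as an aryloxyphosphonium species with the phenol of 2 or 3.

A purely thermal acyl–O esterification running alongside leads to the same 3 and does no harm.

Fallback (known chemistry, sets out from 1 and comes back to the route at 3): the catalytic in situ activation is given up for an isolated, stoichiometric electrophile. Compound 1 is treated with methanesulfonyl chloride and triethylamine in THF at 40 °C, warm enough to keep the C26 alcohol in solution, to give hexacosyl methanesulfonate F1. F1 is then heated with 2 and KHCO3 (1.2 equiv each) in DMF–THF at 70 °C. Bicarbonate deprotonates only the carboxylic acid, so SN2 alkylation of the carboxylate gives 3 while the phenol remains untouched.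

## Further compounds
F1 | step 1 | hexacosyl methanesulfonate | CCCCCCCCCCCCCCCCCCCCCCCCCCOS(C)(=O)=O
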